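## Structural features

The target is a furanoheliangolide: a ten-membered carbocycle (ring B, C1–C10) in which an ether oxygen joins C3 and C10, so that O, C3, C2, C1 and C10 form a 3(2H)-furanone (ring A) with the ketone at C1 and the enol-ether alkene at C2=C3. The furanone is conjugated through C3 with the Z-configured C4=C5 ring alkene, which carries the free C15 hydroxymethyl group on C4. A trans-fused α-methylene-γ-butyrolactone (ring C: O–C6, C7, C11=C13, C12) is annulated at C6/C7 and C8 bears a methacrylate, so C6 (R), C7 (R) and C8 (R) form a contiguous triad, while the quaternary, oxygen-bearing C10 (S) stands alone, separated from C8 only by the C9 methylene. Fragile elements are the two exocyclic Michael acceptors, the dienone-type furanone, the allylic lactone C6–O bond, the primary allylic alcohol, and the latent choice between a 6,12- and an 8,12-lactone; late steps should avoid nucleophiles, strong base and fluoride. The real difficulty is the strained oxygen-bridged ten-membered ring with its quaternary C10, and the relay of configuration from C10 across the ring to C6–C8. The key step exploits the fact that C10 is bonded to both the bridging oxygen and C9 while the same oxygen is bonded to C3: a six-membered ether ring O–C3–C4=C5–C6–C7 with a vinyl group (C8=C9) on C7 and a C2–C1–C10 carbene tether on C3 can deliver O–C10 and C9–C10 in one oxonium ylide rearrangement, closing ring A and ring B together. The E C7=C8 alkene left behind sits exactly where C7–H and C8–O are needed.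

## Logic of the disconnections

36 from 34. The lactone bond O(C6)–C12 is cut; the C6 and C15 hydroxyls are capped as silyl ethers and C12 as a tert-butyl ester. The cut comes last because ring C cannot be closed while C7 is still trigonal (see 28 from 26), and because an acid-only final step spares the two Michael acceptors. Gain: ring C and all free polar groups leave the intermediates. Demand: one acid treatment must cleave the ester and both silyl ethers and close only the 6,12-lactone, so C8 must already be acylated.

34 from 32 and 33. The C8 O–acyl bond is cut. Acylation is placed after methylenation so that no acrylic ester side chain is exposed to an enolate. Gain: the most sensitive side chain is removed. Demand: clean O-acylation of a hindered secondary alcohol beside an acrylate.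

32 from 28 and 29. The C11=C13 bond is cut (Mannich/elimination). It is made on the open-chain ester, not on the lactone, so that deprotection and lactonisation can be merged at the end. Gain: C13 is removed. Demand: enolisation at C11 beside a metallated C8 hydroxyl, which is why C12 is a tert-butyl ester that the alkoxide cannot attack.

28 from 26. C8–O and C7–H are cut back to the E C7=C8 alkene (hydroboration). Two stereocentres become one element of planar chirality. Demand: the borane must add only to the strained alkene, only from its open face, with boron on C8. C1 must already be a vinylogous ester. The C12 carboxyl must not capture the new C8 hydroxyl: a methyl ester would close an 8,12-lactone, and a 6,12-lactone closed before this step would force C5 through the alkene plane and expose the wrong face. Hence the tert-butyl ester and the late lactonisation.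

26 from 24. The C2=C3 alkene is traced back to C2H2–C3H (dehydrogenation). Gain: a saturated oxolan-3-one whose C3 stereocentre can steer C10. Demand: oxidation through the only possible enol (C10 is quaternary), without base strong enough to move C7=C8 into conjugation with the ester.

24 from 22 (key). O–C10 and C9–C10 are cut together, which removes ring A, ring B and the quaternary centre and leaves a monocyclic dihydropyran with three stereocentres. A check of the configurations of this pair against 36 shows them consistent: (3S) can only lead to (10S), C6 is carried unchanged, and (7R) in 22 is stored as the planar chirality that the hydroboration needs. No stereochemical correction is required. What is changed is the functional design: the C12 ester becomes tert-butyl, and the order of the later steps is altered as explained above. Demand: ylide formation faster than 1,2-hydride shift and cyclopropanation, and an E-selective shift.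

22 from 18 and 19. The C1–C10 bond is cut (acyl–diazoalkane bond). Gain: the sensitive diazo group is introduced one step before use. Demand: activation of the C1 acid without strong acid.

18 from 17. The C1 acid goes back to a methyl ester. Demand: two esters of different lability (methyl at C1, tert-butyl at C12) so that hydroxide distinguishes them.

17 from 14 and 16 (16 from 15). The C7–C11 bond is cut at the oxocarbenium stage. Gain: the quaternary ether carbon becomes a hemiketal. Demand: attack of the acetate unit at C7, not at C9, and on the ring face opposite the C6 silyloxy group and the C3 side chain.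

14 from 12 and 13. The C7–C8 bond is cut. Gain: a lactone. Demand: single addition to the lactone carbonyl in the presence of the C1 methyl ester and an acidic C6–H.

12 from 11. The C4=C5 bond is cut (ring-closing metathesis); six-membered ring closure guarantees the Z geometry. Demand: closure onto a 1,1-disubstituted alkene without migration of the β,γ-alkene.

11 from 5 and 10. The ester bond O(C3)–C7 is cut. Gain: two small fragments, each with one stereocentre. Demand: esterification without epimerising C6.

5 from 3 and 4; 3 from 2; 2 from 1. The C2–C3 bond is cut (acetate aldol). C3 is set by catalyst control, and any minor enantiomer is purged as a diastereomer after coupling with enantiopure 10.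

10 from 8, 7 and 6. Only oxidation state and protecting groups change; C6 comes from the chiral pool.

## Other disconnections considered

Alternative 1: The cut is at two carbon–oxygen bonds, O–C6 of the lactone and O–C15, on an intact bridged carbocycle. In the forward sense the macrocyclic dienyl acid A2 (C6=C5–C4=C15 diene, free C12 acrylic acid) would be treated with Pd(OAc)2 and benzoquinone in acetic acid. The carboxylate would add to C6 of the palladium-bound diene and acetate would open the resulting C4–C5–C15 allylpalladium at C15 to give the 15-acetate A1.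
- In its favour: it is a catalytic, well-known 1,4-oxidation of a diene. It would set the lactone, the C4=C5 position and the C15 oxygen in one step and needs neither the hydroboration nor a late methylenation. On end-game functional-group economy it is the better plan.
- Against it here: it makes no carbon–carbon bond and closes neither ring A nor ring B, so the hardest part of the structure moves into the synthesis of A2. The trans lactone requires carboxylate attack on the face that C7 dictates, whereas tethered carboxylates usually give cis-fused lactones. The 4Z geometry depends on the syn/anti form of the allylpalladium. The diene is cross-conjugated with the furanone and so electron-poor, and benzoquinone may add to it. A1 would still need a deacetylation that spares the methacrylate and the lactone.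
- Comparison: structurally weaker (two C–O bonds against two rings, two skeletal bonds and C10); mechanistically of similar risk (face and geometry control in a medium ring in both). Its step economy cannot be judged until a route to A2 exists, and that route would have to solve the problem step 14 addresses.

Alternative 2: The cut is at C7–C8, made as a ring contraction. The thirteen-membered cyclic allyl ether A4, with a tributylstannyl group on C8 and an O–C13 allylic ether linking C8 to C11, would be treated with n-BuLi. Tin–lithium exchange would give the α-alkoxy carbanion, which would attack C7 in a Wittig–Still [2,3] shift, break O–C13 and give the ten-membered enyne A3 with a free C8 hydroxyl and the C11=C13 methylene.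
- In its favour: a carbon–carbon bond between two stereocentres would be made with transfer of configuration, and the large ether ring is easier to close than a ten-membered carbocycle. C8–OH and C13 would appear directly, where the chosen route needs a hydroboration and a separate methylenation; on these atoms the alternative is the better plan. Mechanistically it is the equal of the chosen step: both are [2,3]-sigmatropic shifts that change ring size instead of closing a medium ring end to end.
- Against it here: A4 needs a configurationally defined α-alkoxystannane inside a macrocycle whose own closure is unsolved, stoichiometric tin, and n-BuLi in the presence of a ketal, an alkyne and silyl ethers. The [1,2] shift and the alkene geometry in A4 are open points. Ring A and C10 are not made by the step.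
- Comparison: after A3 there would remain ketal and acetal removal, cyclisation of the ynone to the furanone, oxidation of C12, lactonisation, acylation and desilylation, about eight operations against five after 24. On step economy and on the number of rings and stereocentres set by the key step, the chosen route is ahead.

Alternative 3: The cut is at C1–C2 and O–C3. The open-chain aldoxime A6, which already holds the lactone, the C8 silyl ether and the tertiary C10 alcohol, would be oxidised with NaOCl to the nitrile oxide. This would add to the terminal C2=C3 alkene of the diene and close the isoxazoline and the ten-membered ring in A5. N–O cleavage, oxidation to the 1,3-diketone and cyclodehydration with the C10 hydroxyl would later give ring A.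
- In its favour: C6, C7, C8, C10 and ring C would be set by open-chain chemistry before ring closure. That is a better basis for the C6–C8 triad than the face selectivity of a medium-ring alkene on which the chosen route relies. The regiochemistry (oxygen to the substituted carbon C3) is the normal one for a terminal alkene, and the masked diketone is a proven entry to a 3(2H)-furanone.
- Against it here: the ten-membered carbocycle would be closed end to end, with full transannular and entropic cost, in competition with dimerisation of the nitrile oxide and addition to the internal alkene. A nitrile oxide next to a free tertiary alcohol may fragment. After A5 about seven operations would remain (N–O cleavage, oxidation, cyclodehydration, silyl removal at C8, acylation, methylenation, desilylation).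
- Comparison: it is more convergent and stereochemically the more secure plan, but its key step is the less likely to proceed, because the ring expansion of step 14 avoids exactly the end-to-end closure on which this alternative depends.

Key step: step 14

Assumption: 4, 6 and 19 are taken as purchasable; the antipode of the aldol catalyst in step 3 is chosen by its sense of induction so that 5 is (3S); C12 is carried as a tert-butyl ester and both silyl ethers as tert-butyldimethylsilyl (TBS) ethers, which changes spectator groups only.

## Route

Step 1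
Reactants: 1 2-methylidenepropane-1,3-diol
Product: 2 2-[(tert-butyldimethylsilyloxy)methyl]prop-2-en-1-ol
Conditions: NaH (1.0 equiv), THF, 0 °C to rt; TBSCl (1.0 equiv)
Reagents that add atoms: tert-butyldimethylsilyl chloride (TBSCl), CC(C)(C)[Si](C)(C)Cl
Why: Monosilylation of a symmetric diol through its sparingly soluble monosodium alkoxide (O-silylation); the mono-alkoxide is silylated faster than it equilibrates, so one hydroxyl is capped.

Step 2
Reactants: 2 2-[(tert-butyldimethylsilyloxy)methyl]prop-2-en-1-ol
Product: 3 2-[(tert-butyldimethylsilyloxy)methyl]prop-2-enal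
Conditions: MnO2 (activated, 10 equiv), CH2Cl2, rt
Reagents that add atoms: none
Why: Allylic alcohol oxidation with manganese dioxide; it stops at the enal and leaves the silyl ether alone.

Step 3
Reactants: 3 2-[(tert-butyldimethylsilyloxy)methyl]prop-2-enal; 4 1-(tert-butyldimethylsilyloxy)-1-methoxyethene
Product: 5 methyl (3S)-5-(tert-butyldimethylsilyloxy)-3-hydroxy-4-methylidenepentanoate
Conditions: SiCl4 (1.1 equiv), chiral 1,1'-binaphthyl-2,2'-diamine-derived bisphosphoramide (5 mol %, antipode directing attack to the Si face), iPr2NEt (10 mol %), CH2Cl2, −78 °C; aq. KF/KH2PO4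
Reagents that add atoms: none
Why: Lewis base-catalysed, SiCl4-mediated enantioselective Mukaiyama aldol addition of an acetate silyl ketene acetal to a conjugated aldehyde. C3 is set by catalyst control (Si-face attack gives 3S), and any minor enantiomer is removed later as a diastereomer once 5 is joined to enantiopure 10.

Step 4
Reactants: 6 (2R)-but-3-ene-1,2-diol
Product: 7 (2R)-1,2-bis(tert-butyldimethylsilyloxy)but-3-ene
Conditions: TBSCl (2.5 equiv), imidazole, DMF, rt
Reagents that add atoms: tert-butyldimethylsilyl chloride (TBSCl), CC(C)(C)[Si](C)(C)Cl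
Why: Imidazole-promoted silylation of both hydroxyls; no bond to the stereocentre is touched.

Step 5
Reactants: 7 (2R)-1,2-bis(tert-butyldimethylsilyloxy)but-3-ene
Product: 8 (2R)-2-(tert-butyldimethylsilyloxy)but-3-en-1-ol
Conditions: HF·pyridine, pyridine, THF, 0 °C
Reagents that add atoms: none
Why: Selective desilylation; the unhindered primary silyl ether is cleaved much faster than the secondary allylic one.

Step 6
Reactants: 8 (2R)-2-(tert-butyldimethylsilyloxy)but-3-en-1-ol
Product: 10 (2R)-2-(tert-butyldimethylsilyloxy)but-3-enoic acid, via silyloxy aldehyde 9 (not isolated)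
Conditions: TEMPO (10 mol %), PhI(OAc)2 (2.2 equiv), MeCN/H2O (1:1), rt
Reagents that add atoms: water, O
Why: Nitroxyl (oxoammonium)-catalysed oxidation of the primary alcohol through the aldehyde hydrate to the acid. The near-neutral medium should spare the allylic stereocentre from enolisation and the alkene from migration.

Step 7
Reactants: 5 methyl (3S)-5-(tert-butyldimethylsilyloxy)-3-hydroxy-4-methylidenepentanoate; 10 (2R)-2-(tert-butyldimethylsilyloxy)but-3-enoic acid
Product: 11 methyl (3S)-3-{[(2R)-2-(tert-butyldimethylsilyloxy)but-3-enoyl]oxy}-5-(tert-butyldimethylsilyloxy)-4-methylidenepentanoate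
Conditions: DCC (1.1 equiv), DMAP (5 mol %), CH2Cl2, −20 to 0 °C
Reagents that add atoms: none
Why: Steglich esterification; low temperature and little DMAP should keep the α-silyloxy β,γ-unsaturated acyl unit from epimerising or moving into conjugation.

Step 8
Reactants: 11 methyl (3S)-3-{[(2R)-2-(tert-butyldimethylsilyloxy)but-3-enoyl]oxy}-5-(tert-butyldimethylsilyloxy)-4-methylidenepentanoate
Product: 12 methyl 2-[(2S,5R)-5-(tert-butyldimethylsilyloxy)-3-[(tert-butyldimethylsilyloxy)methyl]-6-oxo-5,6-dihydro-2H-pyran-2-yl]acetate
Conditions: second-generation Grubbs catalyst (5 mol %), 1,4-benzoquinone (10 mol %), toluene (0.005 M), 70 °C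
Reagents that add atoms: none
Why: Ring-closing metathesis to a six-membered unsaturated lactone; the ring size forces the cis (Z) geometry at C4=C5, and benzoquinone suppresses hydride-mediated migration of the β,γ-alkene.

Step 9
Reactants: 12 methyl 2-[(2S,5R)-5-(tert-butyldimethylsilyloxy)-3-[(tert-butyldimethylsilyloxy)methyl]-6-oxo-5,6-dihydro-2H-pyran-2-yl]acetate; 13 vinylmagnesium bromide
Product: 14 methyl 2-[(2S,5R)-6-ethenyl-6-hydroxy-5-(tert-butyldimethylsilyloxy)-3-[(tert-butyldimethylsilyloxy)methyl]-5,6-dihydro-2H-pyran-2-yl]acetate (both epimers at the hemiketal carbon)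
Conditions: CH2=CHMgBr (1.2 equiv), THF, −78 °C; pH 7 buffer
Reagents that add atoms: none
Why: Single Grignard addition to a lactone, held at the tetrahedral hemiketal alkoxide at −78 °C. The α-silyloxy lactone carbonyl is far more electrophilic than the methyl ester, which is expected to survive.

Step 10
Reactants: 15 tert-butyl acetate
Product: 16 1-tert-butoxy-1-(tert-butyldimethylsilyloxy)ethene
Conditions: LiN(iPr)2 (1.05 equiv), THF, −78 °C; TBSCl, DMPU, −78 °C to rt; distillation
Reagents that add atoms: tert-butyldimethylsilyl chloride (TBSCl), CC(C)(C)[Si](C)(C)Cl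
Why: O-Silylation of an ester enolate (silyl ketene acetal formation).

Step 11
Reactants: 14 methyl 2-[(2S,5R)-6-ethenyl-6-hydroxy-5-(tert-butyldimethylsilyloxy)-3-[(tert-butyldimethylsilyloxy)methyl]-5,6-dihydro-2H-pyran-2-yl]acetate; 16 1-tert-butoxy-1-(tert-butyldimethylsilyloxy)ethene
Product: 17 methyl 2-[(2S,5R,6R)-6-(2-tert-butoxy-2-oxoethyl)-6-ethenyl-5-(tert-butyldimethylsilyloxy)-3-[(tert-butyldimethylsilyloxy)methyl]-5,6-dihydro-2H-pyran-2-yl]acetate
Conditions: TMSOTf (0.2 equiv), 16 (2.5 equiv), CH2Cl2, −78 °C
Reagents that add atoms: none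
Why: Lewis acid-promoted substitution of the hemiketal through its 2-vinyl oxocarbenium ion by a silyl ketene acetal (Mukaiyama-type C-glycosylation of a ketose). The nearly flat dihydropyranylium ring should be attacked at C7 from the face opposite both the C6 silyloxy group and the C3 side chain, which places C11 trans and the vinyl group cis to them (7R).

Step 12
Reactants: 17 methyl 2-[(2S,5R,6R)-6-(2-tert-butoxy-2-oxoethyl)-6-ethenyl-5-(tert-butyldimethylsilyloxy)-3-[(tert-butyldimethylsilyloxy)methyl]-5,6-dihydro-2H-pyran-2-yl]acetate
Product: 18 2-[(2S,5R,6R)-6-(2-tert-butoxy-2-oxoethyl)-6-ethenyl-5-(tert-butyldimethylsilyloxy)-3-[(tert-butyldimethylsilyloxy)methyl]-5,6-dihydro-2H-pyran-2-yl]acetic acid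
Conditions: LiOH·H2O (3 equiv), THF/MeOH/H2O (3:1:1), 0 °C to rt; then 1 M HCl to pH 4
Reagents that add atoms: lithium hydroxide, [Li+].[OH-]
Why: Saponification; hydroxide cleaves the methyl ester and leaves the hindered tert-butyl ester and the silyl ethers.

Step 13
Reactants: 18 2-[(2S,5R,6R)-6-(2-tert-butoxy-2-oxoethyl)-6-ethenyl-5-(tert-butyldimethylsilyloxy)-3-[(tert-butyldimethylsilyloxy)methyl]-5,6-dihydro-2H-pyran-2-yl]acetic acid; 19 N-ethyl-N-nitrosourea
Product: 22 tert-butyl 2-[(2R,3R,6S)-6-(3-diazo-2-oxobutyl)-2-ethenyl-3-(tert-butyldimethylsilyloxy)-5-[(tert-butyldimethylsilyloxy)methyl]-3,6-dihydro-2H-pyran-2-yl]acetate, via mixed isobutyl carbonic anhydride 20 (not isolated), via diazoethane 21 (not isolated)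
Conditions: iBuOCOCl (1.1 equiv), N-methylmorpholine (1.2 equiv), THF, −20 °C; then CH3CHN2 in Et2O (from 19, 40% aq. KOH, Et2O, 0 °C; about 3 equiv), −20 to 0 °C
Reagents that add atoms: none
Why: Acylation of a diazoalkane by a mixed carbonic anhydride (Arndt–Eistert-type diazoketone synthesis). The isobutyl carbonate leaving group takes up the proton and falls apart to isobutanol and CO2, so neither an acid chloride nor a strong acid touches the silyl ethers or the tertiary allylic ether.

Step 14
Reactants: 22 tert-butyl 2-[(2R,3R,6S)-6-(3-diazo-2-oxobutyl)-2-ethenyl-3-(tert-butyldimethylsilyloxy)-5-[(tert-butyldimethylsilyloxy)methyl]-3,6-dihydro-2H-pyran-2-yl]acetate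
Product: 24 tert-butyl 2-[(3S,4Z,6R,7E,10S)-6-(tert-butyldimethylsilyloxy)-4-[(tert-butyldimethylsilyloxy)methyl]-10-methyl-1-oxo-3,10-epoxycyclodeca-4,7-dien-7-yl]acetate (germacrane numbering), via bicyclic oxonium ylide 23 (not isolated)
Conditions: Rh2(O2CCPh3)4 (2 mol %), CH2Cl2, −40 to 0 °C, slow addition of 22
Reagents that add atoms: none
Why: Rh2(O2CCPh3)4 expels N2 from 22, and the electrophilic carbene carbon C10 is captured by a lone pair of the ring oxygen 1,5 to it; this closes the oxolan-3-one ring as the five-membered cyclic oxonium ylide 23 (ring A closed by O–C10 bond formation). The ylide then undergoes a suprafacial [2,3]-sigmatropic shift through a five-membered envelope C10–O–C7–C8=C9: C10 bonds to C9, O–C7 breaks and C7=C8 forms, so the ten-membered carbocycle arises by three-atom expansion of the pyran and not by end-to-end closure. The closest known reaction type is the metal carbene-derived oxonium ylide formation and [2,3] rearrangement of 2-vinyl cyclic ethers with a diazoketone tether to oxygen-bridged medium-ring ketones; the methyl-bearing carbene is the only extension. The new stereocentre C10 is fixed by C3, because the chain C4–C9 can span the oxolanone only cis, so (3S) dictates (10S). Ylide formation must outrun 1,2-hydride shift from the C14 methyl (bulky triphenylacetate ligands, low temperature), cyclopropanation of C4=C5 (a trisubstituted alkene flanked by three allylic C–O bonds, hence hindered and electron-poor) and the [1,2] shift (the allylic C7 terminus favours the concerted [2,3] path). The E geometry should follow from bonding through the equatorial lone pair anti to C6–C7, which places C9 over C11 in the envelope. Because the shift is suprafacial, the ether oxygen stays on the alkene face from which it left C7; the (7R) centre of 22 is thereby stored as planar chirality of the E alkene, which step 16 reads out.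

Step 15
Reactants: 24 tert-butyl 2-[(3S,4Z,6R,7E,10S)-6-(tert-butyldimethylsilyloxy)-4-[(tert-butyldimethylsilyloxy)methyl]-10-methyl-1-oxo-3,10-epoxycyclodeca-4,7-dien-7-yl]acetate
Product: 26 tert-butyl 2-[(4Z,6R,7E,10S)-6-(tert-butyldimethylsilyloxy)-4-[(tert-butyldimethylsilyloxy)methyl]-10-methyl-1-oxo-3,10-epoxycyclodeca-2,4,7-trien-7-yl]acetate, via trimethylsilyl enol ether 25 (not isolated)
Conditions: TMSOTf (1.3 equiv), Et3N (2 equiv), CH2Cl2, −78 to 0 °C; then Pd(OAc)2 (1.1 equiv), MeCN, rt
Reagents that add atoms: none
Why: Saegusa–Ito oxidation; only C2 carries enolisable hydrogens (C10 is quaternary), and soft enolisation leaves the β,γ-unsaturated ester untouched. β-Hydride elimination from C3 gives the C2=C3 alkene of the 3(2H)-furanone and removes the C3 stereocentre, which has done its work.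

Step 16
Reactants: 26 tert-butyl 2-[(4Z,6R,7E,10S)-6-(tert-butyldimethylsilyloxy)-4-[(tert-butyldimethylsilyloxy)methyl]-10-methyl-1-oxo-3,10-epoxycyclodeca-2,4,7-trien-7-yl]acetate
Product: 28 tert-butyl 2-[(4Z,6R,7R,8R,10S)-6-(tert-butyldimethylsilyloxy)-4-[(tert-butyldimethylsilyloxy)methyl]-8-hydroxy-10-methyl-1-oxo-3,10-epoxycyclodeca-2,4-dien-7-yl]acetate, via C8 borabicyclononyl borane 27 (not isolated)
Conditions: 9-BBN (1.5 equiv), THF, 0 °C to rt; then 30% H2O2, pH 7 phosphate buffer, 0 °C to rt
Reagents that add atoms: hydrogen peroxide, OO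
Why: Hydroboration–oxidation; syn addition across the strained E alkene from its only open face (turned away from the transannular ether bridge) should place H on C7 anti to the former O–C7 bond and boron on the less substituted C8, giving (7R,8R) after stereoretentive oxidation. A dialkylborane has no second B–H to reduce the neighbouring ester, and the new C8 hydroxyl cannot attack a tert-butyl ester.

Step 17
Reactants: 28 tert-butyl 2-[(4Z,6R,7R,8R,10S)-6-(tert-butyldimethylsilyloxy)-4-[(tert-butyldimethylsilyloxy)methyl]-8-hydroxy-10-methyl-1-oxo-3,10-epoxycyclodeca-2,4-dien-7-yl]acetate; 29 N,N-dimethylmethyleneiminium iodide (Eschenmoser's salt)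
Product: 32 tert-butyl 2-[(4Z,6R,7R,8R,10S)-6-(tert-butyldimethylsilyloxy)-4-[(tert-butyldimethylsilyloxy)methyl]-8-hydroxy-10-methyl-1-oxo-3,10-epoxycyclodeca-2,4-dien-7-yl]prop-2-enoate, via Mannich base 30 (not isolated), via trimethylammonium iodide 31 (not isolated)
Conditions: LiN(SiMe3)2 (2.5 equiv), THF, −78 °C; 29 (3 equiv), −78 to 0 °C; then MeI, MeOH, rt; then NaHCO3 (aq.), CH2Cl2, rt
Reagents that add atoms: none
Why: Mannich aminomethylation of the ester enolate, N-quaternisation and E1cB elimination (Eschenmoser methylenation). The C8 hydroxyl rides through as its alkoxide, which cannot lactonise onto a tert-butyl ester, and no acrylic ester side chain is yet present to intercept the enolate.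

Step 18
Reactants: 32 tert-butyl 2-[(4Z,6R,7R,8R,10S)-6-(tert-butyldimethylsilyloxy)-4-[(tert-butyldimethylsilyloxy)methyl]-8-hydroxy-10-methyl-1-oxo-3,10-epoxycyclodeca-2,4-dien-7-yl]prop-2-enoate; 33 methacrylic anhydride
Product: 34 tert-butyl 2-[(4Z,6R,7R,8R,10S)-6-(tert-butyldimethylsilyloxy)-4-[(tert-butyldimethylsilyloxy)methyl]-10-methyl-8-(2-methylprop-2-enoyloxy)-1-oxo-3,10-epoxycyclodeca-2,4-dien-7-yl]prop-2-enoate
Conditions: 33 (3 equiv), Et3N (4 equiv), DMAP (0.2 equiv), CH2Cl2, 0 °C to rt
Reagents that add atoms: none
Why: DMAP-catalysed acylation of the secondary C8 alcohol; only the O–H bond reacts, so C8 keeps its configuration.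

Step 19
Reactants: 34 tert-butyl 2-[(4Z,6R,7R,8R,10S)-6-(tert-butyldimethylsilyloxy)-4-[(tert-butyldimethylsilyloxy)methyl]-10-methyl-8-(2-methylprop-2-enoyloxy)-1-oxo-3,10-epoxycyclodeca-2,4-dien-7-yl]prop-2-enoate
Product: 36 (4Z,6R,7R,8R,10S)-15-hydroxy-8-(2-methylprop-2-enoyloxy)-1-oxo-3,10-epoxygermacra-2,4,11(13)-trien-12,6-olide (CNP0180483.4), via seco hydroxy acid 35 (not isolated)
Conditions: CF3CO2H/H2O (9:1), 0 °C to rt; then aq. NaHCO3/MeOH work-up
Reagents that add atoms: none
Why: Acidolysis of the tert-butyl ester and of both silyl ethers, followed by acid-catalysed γ-lactonisation of the C12 acid onto the C6 hydroxyl. The trans ring fusion is fixed by the existing C6 and C7 centres, C8 is already acylated so no 8,12-lactone can form, and the acidic finish spares the two Michael acceptors from base and fluoride.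

## Compound list

1 | 2-methylidenepropane-1,3-diol | C=C(CO)CO | starting material
2 | 2-[(tert-butyldimethylsilyloxy)methyl]prop-2-en-1-ol | C=C(CO)CO[Si](C)(C)C(C)(C)C | intermediate
3 | 2-[(tert-butyldimethylsilyloxy)methyl]prop-2-enal | C=C(C=O)CO[Si](C)(C)C(C)(C)C | intermediate
4 | 1-(tert-butyldimethylsilyloxy)-1-methoxyethene (silyl ketene acetal of methyl acetate) | C=C(OC)O[Si](C)(C)C(C)(C)C | starting material
5 | methyl (3S)-5-(tert-butyldimethylsilyloxy)-3-hydroxy-4-methylidenepentanoate | COC(=O)C[C@H](O)C(=C)CO[Si](C)(C)C(C)(C)C | intermediate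
6 | (2R)-but-3-ene-1,2-diol | OC[C@H](O)C=C | starting material
7 | (2R)-1,2-bis(tert-butyldimethylsilyloxy)but-3-ene | CC(C)(C)[Si](C)(C)OC[C@H](O[Si](C)(C)C(C)(C)C)C=C | intermediate
8 | (2R)-2-(tert-butyldimethylsilyloxy)but-3-en-1-ol | OC[C@H](O[Si](C)(C)C(C)(C)C)C=C | intermediate
9 | (2R)-2-(tert-butyldimethylsilyloxy)but-3-enal | O=C[C@H](O[Si](C)(C)C(C)(C)C)C=C | intermediate (not isolated)
10 | (2R)-2-(tert-butyldimethylsilyloxy)but-3-enoic acid | OC(=O)[C@H](O[Si](C)(C)C(C)(C)C)C=C | intermediate
11 | methyl (3S)-3-{[(2R)-2-(tert-butyldimethylsilyloxy)but-3-enoyl]oxy}-5-(tert-butyldimethylsilyloxy)-4-methylidenepentanoate | COC(=O)C[C@H](OC(=O)[C@H](O[Si](C)(C)C(C)(C)C)C=C)C(=C)CO[Si](C)(C)C(C)(C)C | intermediate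
12 | methyl 2-[(2S,5R)-5-(tert-butyldimethylsilyloxy)-3-[(tert-butyldimethylsilyloxy)methyl]-6-oxo-5,6-dihydro-2H-pyran-2-yl]acetate | COC(=O)C[C@@H]1OC(=O)[C@H](O[Si](C)(C)C(C)(C)C)C=C1CO[Si](C)(C)C(C)(C)C | intermediate
13 | vinylmagnesium bromide | C=C[Mg]Br | starting material
14 | methyl 2-[(2S,5R)-6-ethenyl-6-hydroxy-5-(tert-butyldimethylsilyloxy)-3-[(tert-butyldimethylsilyloxy)methyl]-5,6-dihydro-2H-pyran-2-yl]acetate (both hemiketal epimers) | COC(=O)C[C@@H]1OC(O)(C=C)[C@H](O[Si](C)(C)C(C)(C)C)C=C1CO[Si](C)(C)C(C)(C)C | intermediate
15 | tert-butyl acetate | CC(=O)OC(C)(C)C | starting material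
16 | 1-tert-butoxy-1-(tert-butyldimethylsilyloxy)ethene | C=C(OC(C)(C)C)O[Si](C)(C)C(C)(C)C | intermediate
17 | methyl 2-[(2S,5R,6R)-6-(2-tert-butoxy-2-oxoethyl)-6-ethenyl-5-(tert-butyldimethylsilyloxy)-3-[(tert-butyldimethylsilyloxy)methyl]-5,6-dihydro-2H-pyran-2-yl]acetate | COC(=O)C[C@@H]1O[C@@](C=C)(CC(=O)OC(C)(C)C)[C@H](O[Si](C)(C)C(C)(C)C)C=C1CO[Si](C)(C)C(C)(C)C | intermediate
18 | 2-[(2S,5R,6R)-6-(2-tert-butoxy-2-oxoethyl)-6-ethenyl-5-(tert-butyldimethylsilyloxy)-3-[(tert-butyldimethylsilyloxy)methyl]-5,6-dihydro-2H-pyran-2-yl]acetic acid | OC(=O)C[C@@H]1O[C@@](C=C)(CC(=O)OC(C)(C)C)[C@H](O[Si](C)(C)C(C)(C)C)C=C1CO[Si](C)(C)C(C)(C)C | intermediate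
19 | N-ethyl-N-nitrosourea | CCN(N=O)C(N)=O | starting material
20 | mixed anhydride of 18 with isobutyl hydrogen carbonate | CC(C)COC(=O)OC(=O)C[C@@H]1O[C@@](C=C)(CC(=O)OC(C)(C)C)[C@H](O[Si](C)(C)C(C)(C)C)C=C1CO[Si](C)(C)C(C)(C)C | intermediate (not isolated)
21 | diazoethane | CC=[N+]=[N-] | intermediate (not isolated)
22 | tert-butyl 2-[(2R,3R,6S)-6-(3-diazo-2-oxobutyl)-2-ethenyl-3-(tert-butyldimethylsilyloxy)-5-[(tert-butyldimethylsilyloxy)methyl]-3,6-dihydro-2H-pyran-2-yl]acetate | CC(=[N+]=[N-])C(=O)C[C@@H]1O[C@@](C=C)(CC(=O)OC(C)(C)C)[C@H](O[Si](C)(C)C(C)(C)C)C=C1CO[Si](C)(C)C(C)(C)C | intermediate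
23 | bicyclic oxonium ylide (oxolan-3-one fused to the dihydropyran through O and C3; carbanion at C10) | C[C-]1C(=O)C[C@H]2C(CO[Si](C)(C)C(C)(C)C)=C[C@@H](O[Si](C)(C)C(C)(C)C)[C@](C=C)(CC(=O)OC(C)(C)C)[O+]12 | intermediate (not isolated)
24 | tert-butyl 2-[(3S,4Z,6R,7E,10S)-6-(tert-butyldimethylsilyloxy)-4-[(tert-butyldimethylsilyloxy)methyl]-10-methyl-1-oxo-3,10-epoxycyclodeca-4,7-dien-7-yl]acetate | CC(C)(C)OC(=O)C/C1=C\C[C@]2(C)O[C@@H](CC2=O)/C(CO[Si](C)(C)C(C)(C)C)=C\[C@H]1O[Si](C)(C)C(C)(C)C | intermediate
25 | C1 trimethylsilyl enol ether of 24 (C1=C2) | CC(C)(C)OC(=O)C/C1=C\C[C@]2(C)O[C@@H](C=C2O[Si](C)(C)C)/C(CO[Si](C)(C)C(C)(C)C)=C\[C@H]1O[Si](C)(C)C(C)(C)C | intermediate (not isolated)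
26 | tert-butyl 2-[(4Z,6R,7E,10S)-6-(tert-butyldimethylsilyloxy)-4-[(tert-butyldimethylsilyloxy)methyl]-10-methyl-1-oxo-3,10-epoxycyclodeca-2,4,7-trien-7-yl]acetate | CC(C)(C)OC(=O)C/C1=C\C[C@]2(C)OC(=CC2=O)/C(CO[Si](C)(C)C(C)(C)C)=C\[C@H]1O[Si](C)(C)C(C)(C)C | intermediate
27 | C8 (9-borabicyclo[3.3.1]nonan-9-yl) adduct of 26, configuration at C7 and C8 as in 28 | CC(C)(C)OC(=O)C[C@@H]1[C@H](B3C4CCCC3CCC4)C[C@]2(C)OC(=CC2=O)/C(CO[Si](C)(C)C(C)(C)C)=C\[C@H]1O[Si](C)(C)C(C)(C)C | intermediate (not isolated)
28 | tert-butyl 2-[(4Z,6R,7R,8R,10S)-6-(tert-butyldimethylsilyloxy)-4-[(tert-butyldimethylsilyloxy)methyl]-8-hydroxy-10-methyl-1-oxo-3,10-epoxycyclodeca-2,4-dien-7-yl]acetate | CC(C)(C)OC(=O)C[C@@H]1[C@H](O)C[C@]2(C)OC(=CC2=O)/C(CO[Si](C)(C)C(C)(C)C)=C\[C@H]1O[Si](C)(C)C(C)(C)C | intermediate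
29 | N,N-dimethylmethyleneiminium iodide (Eschenmoser's salt) | C=[N+](C)C.[I-] | starting material
30 | C11 dimethylaminomethyl derivative of 28 (Mannich base, both C11 epimers) | CN(C)CC(C(=O)OC(C)(C)C)[C@@H]1[C@H](O)C[C@]2(C)OC(=CC2=O)/C(CO[Si](C)(C)C(C)(C)C)=C\[C@H]1O[Si](C)(C)C(C)(C)C | intermediate (not isolated)
31 | trimethylammonium iodide of 30 | C[N+](C)(C)CC(C(=O)OC(C)(C)C)[C@@H]1[C@H](O)C[C@]2(C)OC(=CC2=O)/C(CO[Si](C)(C)C(C)(C)C)=C\[C@H]1O[Si](C)(C)C(C)(C)C.[I-] | intermediate (not isolated)
32 | tert-butyl 2-[(4Z,6R,7R,8R,10S)-6-(tert-butyldimethylsilyloxy)-4-[(tert-butyldimethylsilyloxy)methyl]-8-hydroxy-10-methyl-1-oxo-3,10-epoxycyclodeca-2,4-dien-7-yl]prop-2-enoate | C=C(C(=O)OC(C)(C)C)[C@@H]1[C@H](O)C[C@]2(C)OC(=CC2=O)/C(CO[Si](C)(C)C(C)(C)C)=C\[C@H]1O[Si](C)(C)C(C)(C)C | intermediate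
33 | methacrylic anhydride | C=C(C)C(=O)OC(=O)C(C)=C | starting material
34 | tert-butyl 2-[(4Z,6R,7R,8R,10S)-6-(tert-butyldimethylsilyloxy)-4-[(tert-butyldimethylsilyloxy)methyl]-10-methyl-8-(2-methylprop-2-enoyloxy)-1-oxo-3,10-epoxycyclodeca-2,4-dien-7-yl]prop-2-enoate | C=C(C)C(=O)O[C@@H]1C[C@]2(C)OC(=CC2=O)/C(CO[Si](C)(C)C(C)(C)C)=C\[C@@H](O[Si](C)(C)C(C)(C)C)[C@@H]1C(=C)C(=O)OC(C)(C)C | intermediate
35 | 2-[(4Z,6R,7S,8R,10S)-6-hydroxy-4-(hydroxymethyl)-10-methyl-8-(2-methylprop-2-enoyloxy)-1-oxo-3,10-epoxycyclodeca-2,4-dien-7-yl]prop-2-enoic acid (same spatial arrangement as 34; the C7 descriptor changes by priority only) | C=C(C)C(=O)O[C@@H]1C[C@]2(C)OC(=CC2=O)/C(CO)=C\[C@@H](O)[C@@H]1C(=C)C(=O)O | intermediate (not isolated)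
36 | (4Z,6R,7R,8R,10S)-15-hydroxy-8-(2-methylprop-2-enoyloxy)-1-oxo-3,10-epoxygermacra-2,4,11(13)-trien-12,6-olide (CNP0180483.4) | C=C(C)C(=O)O[C@@H]1C[C@]2(C)OC(=CC2=O)/C(CO)=C\[C@H]2OC(=O)C(=C)[C@@H]21 | target

## Step count and least certain steps

Total step count: 19 steps (steps 4–6 and step 10 are side branches). Longest linear sequence: 15 steps (steps 1–3, 7–9 and 11–19).

Step 14 (key step). The most likely failure is loss of geometric control: if the carbene is taken up by the axial lone pair of the ring oxygen, the envelope places C9 over C6 and the shift delivers the Z C7=C8 alkene. 1,2-Hydride migration from the C14 methyl and cyclopropanation of C4=C5 may in addition drain the carbene before the ylide forms. The reason is that the two lone pairs differ only modestly in accessibility, and the methyl-bearing carbene is more prone to hydride shift than the unsubstituted carbenes on which this ring expansion rests.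

Step 11. The most likely failure is loss of regiocontrol: attack of the ketene acetal at the vinyl terminus C9 of the conjugated oxocarbenium ion, or conjugate addition to the open-chain vinyl ketone tautomer of 14, together with incomplete face selectivity at the crowded C7. The reason is that C7 is fully substituted while C9 is unhindered. The fallback uses a masked vinyl group and sets out from 12. Ethynylmagnesium bromide (THF, −78 °C) gives the ethynyl hemiketal F1. TMSOTf and 16 give the ethynyl diester F2; an alkynyl oxocarbenium ion is attacked at the ketal carbon, and the linear substituent eases crowding. Semi-hydrogenation (H2, Pd/CaCO3 poisoned with Pb(OAc)2, quinoline) reduces only the terminal alkyne and rejoins the route at 17.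

Step 16. The most likely failure is sluggish addition of the bulky borane to an alkene face that is partly shielded by the C6 silyloxy group, with slow 1,2-reduction of the furanone carbonyl taking over on prolonged reaction. The fallback sets out from 26 and uses a small borane in excess, accepting reduction at C1. BH3·THF (excess, −20 °C), then H2O2 at pH 7, gives the C1,C8-diol F3. MnO2 in CH2Cl2 reoxidises only the allylic C1 alcohol and rejoins the route at 28.

Step 17. The most likely failure is side reaction of the dianion: poor enolisation at C11 beside the C8 alkoxide, or transannular conjugate addition of that alkoxide to the dienone. The fallback removes the alkoxide and sets out from 28. Et3SiCl and imidazole give the triethylsilyl ether F4. LiN(SiMe3)2 and 29, then MeI and NaHCO3 as in step 17, give the silylated acrylate F5. Pyridinium p-toluenesulfonate in MeOH at 0 °C removes the triethylsilyl group selectively and rejoins the route at 32.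

## Further compounds

F1 | step 11 | methyl 2-[(2S,5R)-6-ethynyl-6-hydroxy-5-(tert-butyldimethylsilyloxy)-3-[(tert-butyldimethylsilyloxy)methyl]-5,6-dihydro-2H-pyran-2-yl]acetate (both hemiketal epimers) | COC(=O)C[C@@H]1OC(O)(C#C)[C@H](O[Si](C)(C)C(C)(C)C)C=C1CO[Si](C)(C)C(C)(C)C
F2 | step 11 | ethynyl analogue of 17 (ethynyl in place of ethenyl on the quaternary carbon, same spatial arrangement) | COC(=O)C[C@@H]1O[C@@](C#C)(CC(=O)OC(C)(C)C)[C@H](O[Si](C)(C)C(C)(C)C)C=C1CO[Si](C)(C)C(C)(C)C
F3 | step 16 | C1 alcohol of 28 (1,8-diol, both C1 epimers) | CC(C)(C)OC(=O)C[C@@H]1[C@H](O)C[C@]2(C)OC(=CC2O)/C(CO[Si](C)(C)C(C)(C)C)=C\[C@H]1O[Si](C)(C)C(C)(C)C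
F4 | step 17 | 8-O-triethylsilyl ether of 28 | CC[Si](CC)(CC)O[C@@H]1C[C@]2(C)OC(=CC2=O)/C(CO[Si](C)(C)C(C)(C)C)=C\[C@@H](O[Si](C)(C)C(C)(C)C)[C@@H]1CC(=O)OC(C)(C)C
F5 | step 17 | 8-O-triethylsilyl ether of 32 | CC[Si](CC)(CC)O[C@@H]1C[C@]2(C)OC(=CC2=O)/C(CO[Si](C)(C)C(C)(C)C)=C\[C@@H](O[Si](C)(C)C(C)(C)C)[C@@H]1C(=C)C(=O)OC(C)(C)C
A1 | alternative 1 | 15-O-acetyl derivative of 36 | C=C(C)C(=O)O[C@@H]1C[C@]2(C)OC(=CC2=O)/C(COC(C)=O)=C\[C@H]2OC(=O)C(=C)[C@@H]21
A2 | alternative 1 | macrocyclic dienyl acid: 3,10-epoxy-bridged furanone carbocycle with C4=C15 and C5=C6 alkenes, 8-methacrylate and a C7 acrylic acid side chain, configuration at C7, C8 and C10 as in 36, C5=C6 geometry left open | C=C(C)C(=O)O[C@@H]1C[C@]2(C)OC(=CC2=O)C(=C)C=C[C@@H]1C(=C)C(=O)O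
A3 | alternative 2 | ten-membered enyne carbocycle with C8 hydroxyl and C11=C13 methylene | O[C@@H]1C[C@](C)(OCOC)C2(OCCO2)C#C/C(CO[Si](C)(C)C(C)(C)C)=C\[C@@H](O[Si](C)(C)C(C)(C)C)[C@@H]1C(=C)COCc1ccc(OC)cc1
A4 | alternative 2 | thirteen-membered cyclic allyl ether with a tributylstannyl group on C8, configuration at C6 and C10 as in A3, C8 configuration and C7=C11 geometry left open | CCCC[Sn](CCCC)(CCCC)C1C[C@](C)(OCOC)C2(OCCO2)C#C/C(CO[Si](C)(C)C(C)(C)C)=C\[C@@H](O[Si](C)(C)C(C)(C)C)C=C(COCc2ccc(OC)cc2)CO1
A5 | alternative 3 | isoxazoline-bridged ten-membered carbocycle | CC[Si](CC)(CC)O[C@@H]1C[C@](C)(O)C2=NO[C@H](C2)/C(CO[Si](C)(C)C(C)(C)C)=C\[C@H]2OC(=O)C[C@@H]21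
A6 | alternative 3 | open-chain C1 aldoxime with the C2=C3/C4=C5 diene, configuration at C6, C7, C8 and C10 as in A5, oxime geometry left open | ON=C[C@@](C)(O)C[C@@H](O[Si](CC)(CC)CC)[C@H]1CC(=O)O[C@@H]1/C=C(\C=C)CO[Si](C)(C)C(C)(C)C
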